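**Assumption:** the target is taken exactly as drawn. In quinolizidine numbering (N5; ring A = C1–C4 with the C2 ketone and C3 methyl; ring B = C6–C9), half A is (1S,3S,9R,9aR) and half B is (1R,3S,9S,9aR). Chain 1 joins C9 of half A to C1 of half B; chain 2 joins C9 of half B to C1 of half A.

## Retrosynthetic overview

1. 34 ⇐ hydrogenation of macrocyclic alkene 33 ⇐ ring-closing metathesis in chain 2 of the seco bis-quinolizidinone 32 (16-membered ring closed last).
2. Ring A of half A (key step): aza-Diels–Alder [4+2] of the cyclic N–H iminium ion, made from the ring B lactam of 28, with 2-silyloxydiene 29; the diene enters anti to the C9 chain (9,9a-trans).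
3. Ring A of half B: formal aza-[4+2] annulation of activated lactam 21 with silyloxydiene 24 (C–C coupling, then 6-endo aza-Michael), then hydride delivery to C9a anti to the C9 chain (9,9a-cis).
4. Both ring B lactams come from the two enantiomers of cyclohex-3-ene-1-carboxylic acid (ozonolysis, lactone-to-lactam switch, Negishi chain extension). C9 is bought, C9a is relayed from C9, and C1 and C3 are set by equilibration next to the ketone.
5. Ring order: ring B of half A, ring B of half B, ring A of half B, ring A of half A, macrocycle.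

## Route

Step 1
Reactants: 1 (S)-cyclohex-3-ene-1-carboxylic acid
Product: 3 (3S)-3-(3-hydroxypropyl)oxolan-2-one, via dihydroxy acid 2 (not isolated)
Conditions: O3, CH2Cl2/MeOH, −78 °C; NaBH4, −78 °C to rt; 2 M HCl to pH 2, rt
Reagents that add atoms: ozone, [O-][O+]=O
Why: Ozonolysis with reductive work-up gives the diol acid, which lactonises to the five-membered γ-lactone on the two-carbon arm and leaves the three-carbon arm as a free primary alcohol, without touching the bought stereocentre.

Step 2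
Reactants: 3 (3S)-3-(3-hydroxypropyl)oxolan-2-one
Product: 6 (3S)-3-(2-hydroxyethyl)piperidin-2-one, via azide 4 (not isolated), via amine 5 (not isolated)
Conditions: PPh3, DIAD, (PhO)2P(O)N3, THF, 0 °C to rt; then PPh3, H2O, 60 °C
Reagents that add atoms: diphenylphosphoryl azide, [N-]=[N+]=NP(=O)(Oc1ccccc1)Oc1ccccc1
Why: Mitsunobu azidation and Staudinger reduction give a primary amine that opens the γ-lactone to the more stable six-membered lactam (ring B) and frees the 2-hydroxyethyl arm, with no bond to the stereocentre broken.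

Step 3
Reactants: 6 (3S)-3-(2-hydroxyethyl)piperidin-2-one
Product: 7 (3S)-3-(2-iodoethyl)piperidin-2-one
Conditions: I2, PPh3, imidazole, CH2Cl2, 0 °C to rt
Reagents that add atoms: iodine, II
Why: Appel iodination of the primary alcohol proceeds under neutral conditions that leave the lactam and the α-stereocentre alone.

Step 4
Reactants: 7 (3S)-3-(2-iodoethyl)piperidin-2-one; 8 (4-cyanobutyl)zinc bromide
Product: 9 7-[(3R)-2-oxopiperidin-3-yl]heptanenitrile
Conditions: Pd2(dba)3 (2 mol %), PCyp3 (8 mol %), N-methylimidazole, THF/NMP, 80 °C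
Reagents that add atoms: none
Why: Negishi alkyl–alkyl coupling on zerovalent palladium with a bulky trialkylphosphine outruns β-hydride elimination and tolerates the nitrile and the lactam N–H (the descriptor changes only through CIP priorities).

Step 5
Reactants: 9 7-[(3R)-2-oxopiperidin-3-yl]heptanenitrile; 10 isopropenylmagnesium bromide
Product: 11 (3R)-3-(8-methyl-7-oxonon-8-en-1-yl)piperidin-2-one
Conditions: 10 (3 equiv), THF, 0 °C to rt; 1 M HCl, 0 °C
Reagents that add atoms: water, O
Why: Grignard addition to the nitrile stops at the N-magnesio ketimine, which is hydrolysed on work-up to the isopropenyl ketone, the first equivalent of reagent only deprotonating the lactam.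

Step 6
Reactants: 12 (R)-cyclohex-3-ene-1-carboxylic acid
Product: 14 (3R)-3-(3-hydroxypropyl)oxolan-2-one, via dihydroxy acid 13 (not isolated)
Conditions: O3, CH2Cl2/MeOH, −78 °C; NaBH4, −78 °C to rt; 2 M HCl to pH 2, rt
Reagents that add atoms: ozone, [O-][O+]=O
Why: Same ozonolysis, reduction and γ-lactonisation as step 1 in the enantiomeric series.

Step 7
Reactants: 14 (3R)-3-(3-hydroxypropyl)oxolan-2-one
Product: 17 (3R)-3-(2-hydroxyethyl)piperidin-2-one, via azide 15 (not isolated), via amine 16 (not isolated)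
Conditions: PPh3, DIAD, (PhO)2P(O)N3, THF, 0 °C to rt; then PPh3, H2O, 60 °C
Reagents that add atoms: diphenylphosphoryl azide, [N-]=[N+]=NP(=O)(Oc1ccccc1)Oc1ccccc1
Why: Same Mitsunobu azidation, Staudinger reduction and lactone-to-lactam transacylation as step 2.

Step 8
Reactants: 17 (3R)-3-(2-hydroxyethyl)piperidin-2-one
Product: 18 (3R)-3-(2-iodoethyl)piperidin-2-one
Conditions: I2, PPh3, imidazole, CH2Cl2, 0 °C to rt
Reagents that add atoms: iodine, II
Why: Appel iodination as in step 3.

Step 9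
Reactants: 18 (3R)-3-(2-iodoethyl)piperidin-2-one; 19 vinylmagnesium bromide
Product: 21 (3S)-3-(but-3-en-1-yl)piperidin-2-one, via vinylzinc bromide 20 (not isolated)
Conditions: 19, ZnBr2, THF, 0 °C; then 18, Pd2(dba)3 (2 mol %), PCyp3 (8 mol %), N-methylimidazole, THF/NMP, 80 °C
Reagents that add atoms: none
Why: Transmetalation to the mild alkenylzinc reagent and Negishi coupling with the primary iodide install the terminal alkene needed for the later ring closure without base strong enough to epimerise C3.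

Step 10
Reactants: 22 pent-4-enenitrile; 10 isopropenylmagnesium bromide
Product: 23 2-methylhepta-1,6-dien-3-one
Conditions: THF, 0 °C to rt; 1 M HCl, 0 °C
Reagents that add atoms: water, O
Why: Grignard addition to the nitrile and hydrolysis of the ketimine give the cross-conjugated enone that carries the future C1 allyl group of half A.

Step 11
Reactants: 11 (3R)-3-(8-methyl-7-oxonon-8-en-1-yl)piperidin-2-one
Product: 24 (3R)-1-[tert-butyl(dimethyl)silyl]-3-[(6Z)-7-{[tert-butyl(dimethyl)silyl]oxy}-8-methylnona-6,8-dien-1-yl]piperidin-2-one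
Conditions: TBSOTf (2.3 equiv), Et3N, CH2Cl2, −78 to 0 °C; salts removed with pentane under argon, used crude
Reagents that add atoms: tert-butyldimethylsilyl trifluoromethanesulfonate, CC(C)(C)[Si](C)(C)OS(=O)(=O)C(F)(F)F
Why: Soft enolisation on the only enolisable side gives the (Z)-2-silyloxydiene, and N-silylation blocks the lactam as a competing nucleophile in the next step.

Step 12
Reactants: 21 (3S)-3-(but-3-en-1-yl)piperidin-2-one; 24 the bis-silylated silyloxydiene
Product: 27 (9S)-9-(but-3-en-1-yl)-3-methyl-1-{5-[(3R)-2-oxopiperidin-3-yl]pentyl}-3,4,6,7,8,9-hexahydro-2H-quinolizin-2-one (C3 epimers), via imidoyl triflate 25 (not isolated), via vinylogous amide 26 (not isolated)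
Conditions: 21, Tf2O, 2-fluoropyridine, CH2Cl2, −78 to 0 °C; then 24, −78 °C to rt; then K2CO3, MeOH, 50 °C
Reagents that add atoms: none
Why: Electrophilic amide activation lets the silyl enol ether carbon add to the lactam carbon (Mukaiyama-type addition–elimination) to give the hydrogen-bonded (Z)-vinylogous amide, whose N–H then closes ring A by 6-endo aza-Michael addition to the isopropenyl ketone (a formal aza-[4+2] annulation), with C9 being the bought centre and C3 left to be equilibrated later.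

Step 13
Reactants: 27 the bicyclic vinylogous amide
Product: 28 (1R,3S,9S,9aR)-9-(but-3-en-1-yl)-3-methyl-1-{5-[(3R)-2-oxopiperidin-3-yl]pentyl}octahydro-2H-quinolizin-2-one
Conditions: Et3SiH, CF3CO2H, CH2Cl2, 0 °C to rt; then K2CO3, MeOH, rt
Reagents that add atoms: none
Why: In this ionic hydrogenation the C9 butenyl group sits pseudoaxial to escape A(1,3) strain with the C1 chain, so hydride adds to C9a of the protonated vinylogous amide from the opposite face (H9a trans to butenyl, 9,9a-cis), and the mild base step then places the C1 chain and C3 methyl equatorial by enolisation.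

Step 14
Reactants: 23 2-methylhepta-1,6-dien-3-one
Product: 29 tert-butyl(dimethyl){[(3Z)-2-methylhepta-1,3,6-trien-3-yl]oxy}silane
Conditions: TBSOTf, Et3N, CH2Cl2, −78 to 0 °C
Reagents that add atoms: tert-butyldimethylsilyl trifluoromethanesulfonate, CC(C)(C)[Si](C)(C)OS(=O)(=O)C(F)(F)F
Why: Kinetic silylation at the only α-CH2 gives the 2-silyloxydiene for the cycloaddition.

Step 15
Reactants: 28 the half B quinolizidinone with pendant lactam; 29 the silyloxydiene
Product: 32 (1R,3S,9S,9aR)-9-(but-3-en-1-yl)-3-methyl-1-{5-[(1S,3S,9R,9aR)-3-methyl-2-oxo-1-(prop-2-en-1-yl)octahydro-2H-quinolizin-9-yl]pentyl}octahydro-2H-quinolizin-2-one, via cyclic imine 30 (not isolated), via silyl enol ether 31 (not isolated)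
Conditions: 28, TfOH (1.0 equiv), CH2Cl2, −78 °C; 2-fluoropyridine, Tf2O, −78 to 0 °C; Et3SiH, rt; then 29, −78 °C to rt; 1 M HCl, THF; then K2CO3, MeOH, rt
Reagents that add atoms: none
Why: With the tertiary amine parked as its triflate salt, the lactam is reduced through its O-triflyl iminium ion to the cyclic N–H iminium ion, which undergoes the aza-Diels–Alder [4+2] with the silyloxydiene on the face anti to the C9 chain (9,9a-trans), and hydrolysis plus mild equilibration leave the C1 allyl axial (an equatorial group would clash with the equatorial C9 chain) and the C3 methyl equatorial.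

Step 16
Reactants: 32 the seco bis-quinolizidinone
Product: 33 macrocyclic alkene (E/Z mixture)
Conditions: p-TsOH·H2O (2.1 equiv), second-generation Grubbs catalyst (10 mol %), CH2Cl2 (1 mM), 40 °C; NaHCO3 work-up
Reagents that add atoms: none
Why: Ring-closing metathesis of the only two terminal alkenes of the bis-ammonium salt closes the 16-membered ring with loss of ethene, and protonation keeps the amines from binding ruthenium and from opening the β-amino ketones.

Step 17
Reactants: 33 macrocyclic alkene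
Product: 34 the target
Conditions: H2 (1 atm), Pd/C, EtOAc, rt
Reagents that add atoms: none
Why: Neutral heterogeneous hydrogenation saturates the isolated disubstituted alkene and leaves the ketones and all eight stereocentres untouched.

## Compound list

1 | (S)-cyclohex-3-ene-1-carboxylic acid | OC(=O)[C@@H]1CC=CCC1 | starting material
2 | (2S)-5-hydroxy-2-(2-hydroxyethyl)pentanoic acid | OC(=O)[C@H](CCO)CCCO | intermediate
3 | (3S)-3-(3-hydroxypropyl)oxolan-2-one | O=C1OCC[C@@H]1CCCO | intermediate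
4 | (3S)-3-(3-azidopropyl)oxolan-2-one | O=C1OCC[C@@H]1CCCN=[N+]=[N-] | intermediate
5 | (3S)-3-(3-aminopropyl)oxolan-2-one | O=C1OCC[C@@H]1CCCN | intermediate
6 | (3S)-3-(2-hydroxyethyl)piperidin-2-one | O=C1NCCC[C@H]1CCO | intermediate
7 | (3S)-3-(2-iodoethyl)piperidin-2-one | O=C1NCCC[C@H]1CCI | intermediate
8 | (4-cyanobutyl)zinc bromide (THF solution) | N#CCCCC[Zn]Br | starting material
9 | 7-[(3R)-2-oxopiperidin-3-yl]heptanenitrile | O=C1NCCC[C@H]1CCCCCCC#N | intermediate
10 | isopropenylmagnesium bromide | CC(=C)[Mg]Br | starting material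
11 | (3R)-3-(8-methyl-7-oxonon-8-en-1-yl)piperidin-2-one | O=C1NCCC[C@H]1CCCCCCC(=O)C(C)=C | intermediate
12 | (R)-cyclohex-3-ene-1-carboxylic acid | OC(=O)[C@H]1CC=CCC1 | starting material
13 | (2R)-5-hydroxy-2-(2-hydroxyethyl)pentanoic acid | OC(=O)[C@@H](CCO)CCCO | intermediate
14 | (3R)-3-(3-hydroxypropyl)oxolan-2-one | O=C1OCC[C@H]1CCCO | intermediate
15 | (3R)-3-(3-azidopropyl)oxolan-2-one | O=C1OCC[C@H]1CCCN=[N+]=[N-] | intermediate
16 | (3R)-3-(3-aminopropyl)oxolan-2-one | O=C1OCC[C@H]1CCCN | intermediate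
17 | (3R)-3-(2-hydroxyethyl)piperidin-2-one | O=C1NCCC[C@@H]1CCO | intermediate
18 | (3R)-3-(2-iodoethyl)piperidin-2-one | O=C1NCCC[C@@H]1CCI | intermediate
19 | vinylmagnesium bromide | C=C[Mg]Br | starting material
20 | vinylzinc bromide | C=C[Zn]Br | intermediate
21 | (3S)-3-(but-3-en-1-yl)piperidin-2-one | O=C1NCCC[C@@H]1CCC=C | intermediate
22 | pent-4-enenitrile | C=CCCC#N | starting material
23 | 2-methylhepta-1,6-dien-3-one | C=CCCC(=O)C(C)=C | intermediate
24 | (3R)-1-[tert-butyl(dimethyl)silyl]-3-[(6Z)-7-{[tert-butyl(dimethyl)silyl]oxy}-8-methylnona-6,8-dien-1-yl]piperidin-2-one | O=C1N([Si](C)(C)C(C)(C)C)CCC[C@H]1CCCCC/C=C(\O[Si](C)(C)C(C)(C)C)C(C)=C | intermediate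
25 | (5S)-5-(but-3-en-1-yl)-2,3,4,5-tetrahydropyridin-6-yl trifluoromethanesulfonate | C=CCC[C@H]1CCCN=C1OS(=O)(=O)C(F)(F)F | intermediate
26 | (3R)-3-{(6Z)-6-[(3S)-3-(but-3-en-1-yl)piperidin-2-ylidene]-8-methyl-7-oxonon-8-en-1-yl}piperidin-2-one | C=CCC[C@H]1CCCN/C1=C(\C(=O)C(C)=C)CCCCC[C@@H]2CCCNC2=O | intermediate
27 | (9S)-9-(but-3-en-1-yl)-3-methyl-1-{5-[(3R)-2-oxopiperidin-3-yl]pentyl}-3,4,6,7,8,9-hexahydro-2H-quinolizin-2-one (C3 epimers) | C=CCC[C@H]1CCCN2CC(C)C(=O)C(CCCCC[C@@H]3CCCNC3=O)=C12 | intermediate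
28 | (1R,3S,9S,9aR)-9-(but-3-en-1-yl)-3-methyl-1-{5-[(3R)-2-oxopiperidin-3-yl]pentyl}octahydro-2H-quinolizin-2-one | C=CCC[C@H]1CCCN2C[C@H](C)C(=O)[C@H](CCCCC[C@@H]3CCCNC3=O)[C@@H]12 | intermediate
29 | tert-butyl(dimethyl){[(3Z)-2-methylhepta-1,3,6-trien-3-yl]oxy}silane | C=C(C)/C(O[Si](C)(C)C(C)(C)C)=C/CC=C | intermediate
30 | (1R,3S,9S,9aR)-9-(but-3-en-1-yl)-3-methyl-1-{5-[(3R)-2,3,4,5-tetrahydropyridin-3-yl]pentyl}octahydro-2H-quinolizin-2-one (present as its iminium triflate) | C=CCC[C@H]1CCCN2C[C@H](C)C(=O)[C@H](CCCCC[C@@H]3CCCN=C3)[C@@H]12 | intermediate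
31 | (1R,3S,9S,9aR)-9-(but-3-en-1-yl)-1-{5-[(9R,9aR)-2-{[tert-butyl(dimethyl)silyl]oxy}-3-methyl-1-(prop-2-en-1-yl)-1,6,7,8,9,9a-hexahydro-4H-quinolizin-9-yl]pentyl}-3-methyloctahydro-2H-quinolizin-2-one (C1 of the enol ether ring not yet fixed) | C=CCC[C@H]1CCCN2C[C@H](C)C(=O)[C@H](CCCCC[C@@H]3CCCN4CC(C)=C(O[Si](C)(C)C(C)(C)C)C(CC=C)[C@@H]34)[C@@H]12 | intermediate
32 | (1R,3S,9S,9aR)-9-(but-3-en-1-yl)-3-methyl-1-{5-[(1S,3S,9R,9aR)-3-methyl-2-oxo-1-(prop-2-en-1-yl)octahydro-2H-quinolizin-9-yl]pentyl}octahydro-2H-quinolizin-2-one | C=CCC[C@H]1CCCN2C[C@H](C)C(=O)[C@H](CCCCC[C@@H]3CCCN4C[C@H](C)C(=O)[C@@H](CC=C)[C@@H]34)[C@@H]12 | intermediate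
33 | macrocyclic alkene: the target skeleton with a C=C (E/Z) at the third and fourth carbons of chain 2 counted from C9 of half B, stereocentres as in 34 | C[C@H]1CN2CCC[C@H]3CCCCC[C@H]4C(=O)[C@@H](C)CN5CCC[C@H](CCC=CC[C@H](C1=O)[C@@H]32)[C@H]45 | intermediate
34 | CNP0268544.8, the 16-membered bis(3-methylquinolizidin-2-one) with half A (1S,3S,9R,9aR) and half B (1R,3S,9S,9aR) | C[C@H]1CN2CCC[C@H]3CCCCC[C@H]4C(=O)[C@@H](C)CN5CCC[C@H](CCCCC[C@H](C1=O)[C@@H]32)[C@H]45 | target

## Step count and risk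

Total steps: 17. Longest linear sequence: 11 steps (steps 1–5, 11, 12, 13, 15, 16, 17).

The stereochemical outcomes at C9a in steps 13 and 15, and the thermodynamic preference at C1 and C3, are argued from conformational analysis of each quinolizidinone unit; they have not been verified for these substrates.

**Most likely to fail: step 12** (amide activation and C–C coupling). The imidoyl triflate 25 may lose C9 integrity by tautomerisation, or the silyloxydiene may not add to it. The fallback is a sulfide contraction and sets out from 21 and 24. Lactam 21 is thionated with Lawesson's reagent to (3S)-3-(but-3-en-1-yl)piperidine-2-thione F1. Diene 24 is brominated with NBS at the enol ether carbon, and aqueous work-up frees the lactam N–H to give (3R)-3-(6-bromo-8-methyl-7-oxonon-8-en-1-yl)piperidin-2-one F2 (both configurations at the C–Br carbon). S-Alkylation of F1 with F2 followed by PPh3/Et3N sulfur extrusion gives the vinylogous amide, and the fallback comes back to the route at 26, which is cyclised to 27 with K2CO3/MeOH as before.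

**Second: step 15** (late lactam reduction and aza-Diels–Alder beside an ammonium ketone, with anti selectivity not proven for this iminium). The fallback reverses the order of the two annulations and sets out from 9.
- Nitrile 9 is put through the same Tf2O/2-fluoropyridine/Et3SiH sequence and the aza-Diels–Alder with 29, now with no amine or ketone present, to give 7-[(9R,9aR)-2-{[tert-butyl(dimethyl)silyl]oxy}-3-methyl-1-(prop-2-en-1-yl)-1,6,7,8,9,9a-hexahydro-4H-quinolizin-9-yl]heptanenitrile F3.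
- Its nitrile is converted with 10 (mild hydrolysis, enol ether kept) into the isopropenyl ketone (9R,9aR)-2-{[tert-butyl(dimethyl)silyl]oxy}-3-methyl-9-(8-methyl-7-oxonon-8-en-1-yl)-1-(prop-2-en-1-yl)-1,6,7,8,9,9a-hexahydro-4H-quinolizine F4.
- TBSOTf/Et3N gives the bis-silyl diene, the (6Z)-7-silyloxy-8-methylnona-6,8-dienyl analogue F5.
- F5, as its triflate salt, is added to 25 freshly made from 21; K2CO3/MeOH then dilute HCl give (9S)-9-(but-3-en-1-yl)-3-methyl-1-{5-[(1S,3S,9R,9aR)-3-methyl-2-oxo-1-(prop-2-en-1-yl)octahydro-2H-quinolizin-9-yl]pentyl}-3,4,6,7,8,9-hexahydro-2H-quinolizin-2-one F6.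
- Et3SiH/CF3CO2H followed by K2CO3/MeOH reduces F6, and the fallback comes back to the route at 32.

**Third: step 16** (macrocyclic ring-closing metathesis, which may give oligomers or isomerise the allyl ketone). The fallback closes the macrocycle by the cycloaddition instead and sets out from 28. As its p-TsOH salt, 28 undergoes cross-metathesis with an excess of 23 (only the monosubstituted alkenes react) to give the enone (1R,3S,9S,9aR)-3-methyl-9-(7-methyl-6-oxoocta-3,7-dien-1-yl)-1-{5-[(3R)-2-oxopiperidin-3-yl]pentyl}octahydro-2H-quinolizin-2-one F7. TBSOTf/Et3N with bicarbonate work-up gives the bis(silyl enol ether) with a silyloxydiene at the chain end and a silyl enol ether at C2 of half B, F8. The reductive lactam activation of step 15, run at 1 mM, lets the tethered silyloxydiene add to the iminium ion; acid hydrolysis and K2CO3/MeOH follow, and the fallback comes back to the route at 33.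

## Further compounds

F1 | step 12 | (3S)-3-(but-3-en-1-yl)piperidine-2-thione | S=C1NCCC[C@@H]1CCC=C
F2 | step 12 | (3R)-3-(6-bromo-8-methyl-7-oxonon-8-en-1-yl)piperidin-2-one | O=C1NCCC[C@H]1CCCCCC(Br)C(=O)C(C)=C
F3 | step 15 | 7-[(9R,9aR)-2-{[tert-butyl(dimethyl)silyl]oxy}-3-methyl-1-(prop-2-en-1-yl)-1,6,7,8,9,9a-hexahydro-4H-quinolizin-9-yl]heptanenitrile | N#CCCCCCC[C@@H]1CCCN2CC(C)=C(O[Si](C)(C)C(C)(C)C)C(CC=C)[C@@H]12
F4 | step 15 | (9R,9aR)-2-{[tert-butyl(dimethyl)silyl]oxy}-3-methyl-9-(8-methyl-7-oxonon-8-en-1-yl)-1-(prop-2-en-1-yl)-1,6,7,8,9,9a-hexahydro-4H-quinolizine | C=C(C)C(=O)CCCCCC[C@@H]1CCCN2CC(C)=C(O[Si](C)(C)C(C)(C)C)C(CC=C)[C@@H]12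
F5 | step 15 | (9R,9aR)-2-{[tert-butyl(dimethyl)silyl]oxy}-9-[(6Z)-7-{[tert-butyl(dimethyl)silyl]oxy}-8-methylnona-6,8-dien-1-yl]-3-methyl-1-(prop-2-en-1-yl)-1,6,7,8,9,9a-hexahydro-4H-quinolizine | C=C(C)/C(O[Si](C)(C)C(C)(C)C)=C/CCCCC[C@@H]1CCCN2CC(C)=C(O[Si](C)(C)C(C)(C)C)C(CC=C)[C@@H]12
F6 | step 15 | (9S)-9-(but-3-en-1-yl)-3-methyl-1-{5-[(1S,3S,9R,9aR)-3-methyl-2-oxo-1-(prop-2-en-1-yl)octahydro-2H-quinolizin-9-yl]pentyl}-3,4,6,7,8,9-hexahydro-2H-quinolizin-2-one | C=CCC[C@H]1CCCN2CC(C)C(=O)C(CCCCC[C@@H]3CCCN4C[C@H](C)C(=O)[C@@H](CC=C)[C@@H]34)=C12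
F7 | step 16 | (1R,3S,9S,9aR)-3-methyl-9-(7-methyl-6-oxoocta-3,7-dien-1-yl)-1-{5-[(3R)-2-oxopiperidin-3-yl]pentyl}octahydro-2H-quinolizin-2-one | C=C(C)C(=O)CCC=CCC[C@H]1CCCN2C[C@H](C)C(=O)[C@H](CCCCC[C@@H]3CCCNC3=O)[C@@H]12
F8 | step 16 | (3R)-3-{5-[(1R,9S,9aR)-2-{[tert-butyl(dimethyl)silyl]oxy}-9-[(5Z)-6-{[tert-butyl(dimethyl)silyl]oxy}-7-methylocta-3,5,7-trien-1-yl]-3-methyl-1,6,7,8,9,9a-hexahydro-4H-quinolizin-1-yl]pentyl}piperidin-2-one | C=C(C)/C(O[Si](C)(C)C(C)(C)C)=C/CC=CCC[C@H]1CCCN2CC(C)=C(O[Si](C)(C)C(C)(C)C)[C@H](CCCCC[C@@H]3CCCNC3=O)[C@@H]12
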